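**Retrosynthetic overview**
1. Feature used: ring A and ring B are alike. In each, C1 carries the butyryl group, the oxygens on C2 and C6 on either side of it are free OH, and the only OCH3 sits on C4, between the C3 methyl and the C5 methylene carbon, opposite the ketone. A ketone installed late can therefore single out its two neighbouring ethers for cleavage.
2. Last disconnection: the four O–H groups at C2 and C6 of both rings go back to methyl ethers, to be removed under the direction of the adjacent ketones.
3. Key disconnection: both C1–C(=O) bonds, by twofold Friedel–Crafts acylation of bis(2,4,6-trimethoxy-3-methylphenyl)methane with two equivalents of butyryl chloride.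
4. The diarylmethane is cut at its two aryl–CH2 bonds into two molecules of 2,4,6-trimethoxytoluene (ring lithiation) and ethyl formate as the one-carbon bridge; the carbinol oxygen is then removed by ionic hydrogenation.
5. No ring is formed. Both benzene rings come from 2,4,6-trimethoxytoluene, whose two unsubstituted carbons are equivalent, so the bridge is set without a regiochemical question and the symmetry is given up only when the ketones arrive.

Key step: step 3

Remark: ring atoms are numbered as in the overview (C1 butyryl, C2 and C6 oxygen, C3 methyl, C4 methoxy, C5 methylene bridge), whereas the systematic names in the compound list count the other way round the ring, so that the bridge carbon is locant 3 and the methyl carbon locant 5 there; 2,4,6-trimethoxytoluene is assumed to be a commercial compound.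

**Route**

Step 1
Reactants: 1 2,4,6-trimethoxytoluene (two equivalents are consumed); 2 ethyl formate
Product: 5 bis(2,4,6-trimethoxy-3-methylphenyl)methanol, via aryllithium 3 (not isolated), via aryl aldehyde 4 (not isolated)
Conditions: 1 (2.3 equiv), n-BuLi (2.2 equiv), TMEDA (2.2 equiv), THF, 0 °C to rt; HCO2Et (1.0 equiv), −78 °C to rt; then H2O
Reagents that add atoms: 2,4,6-trimethoxytoluene (second equivalent), Cc1c(OC)cc(OC)cc1OC
Why: Directed ortho-lithiation at the ring C–H between two methoxy groups gives aryllithium 3, two equivalents of which add to ethyl formate (addition, loss of ethoxide to aldehyde 4, second 1,2-addition) to give the symmetric diarylcarbinol, whose carbinol carbon is not a stereocentre because both aryl groups are the same.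

Step 2
Reactants: 5 bis(2,4,6-trimethoxy-3-methylphenyl)methanol
Product: 6 bis(2,4,6-trimethoxy-3-methylphenyl)methane
Conditions: Et3SiH (3 equiv), TFA (5 equiv), CH2Cl2, 0 °C
Reagents that add atoms: none
Why: Ionic hydrogenation should work because TFA ionises the doubly benzylic alcohol to a diarylmethyl cation stabilised by the ortho and para methoxy groups of both rings, and Et3SiH transfers hydride to that cation.

Step 3
Reactants: 6 bis(2,4,6-trimethoxy-3-methylphenyl)methane; 7 butyryl chloride (two equivalents are consumed, one per ring)
Product: 9 1,1'-[methylenebis(2,4,6-trimethoxy-5-methyl-3,1-phenylene)]bis(butan-1-one), via monoketone 8 (not isolated)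
Conditions: n-PrCOCl (2.5 equiv), SnCl4 (2.5 equiv), CH2Cl2, −40 to 0 °C; cold 1 M HCl
Reagents that add atoms: butyryl chloride (second equivalent), CCCC(=O)Cl
Why: SnCl4 turns butyryl chloride into an acylium-type electrophile, and C1, the only hydrogen-bearing carbon of each ring, with methoxy groups at both ortho positions and at the para position, adds to it; the arenium ion then gives up the C1 proton and leaves the aryl ketone bound to SnCl4 until the quench. The closest known reaction type is the Friedel–Crafts acylation of phloroglucinol trimethyl ethers with acid chlorides and SnCl4 or AlCl3. No ring is closed and no stereocentre is formed; the two C1–C(=O) bonds, one from each molecule of butyryl chloride, are the only skeletal bonds made. The step must substitute the C1 hydrogen without ipso attack of the electrophile or of a proton at C5, which would expel a stabilised trimethoxybenzyl cation and break the bridge; the free C–H position is less hindered than the fully substituted carbons and loses its proton irreversibly, and SnCl4 below 0 °C should keep the medium too mild for dealkylation. Because the CH2 bridge insulates the rings from each other, the ketone of monoketone 8 lowers the nucleophilicity of its own arene only, and the second arene is then acylated by the second equivalent of butyryl chloride. Partial loss of an ortho methyl ether under SnCl4 would do no harm, since these ethers are removed in step 4.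

Step 4
Reactants: 9 1,1'-[methylenebis(2,4,6-trimethoxy-5-methyl-3,1-phenylene)]bis(butan-1-one)
Product: 10 methylenebis(aspidinol)
Conditions: BCl3 (1 M in CH2Cl2, 8 equiv), CH2Cl2, −78 to 0 °C; then H2O
Reagents that add atoms: none
Why: Chelation-controlled ortho-demethylation of an aryl ketone: BCl3 binds each carbonyl oxygen and, through a six-membered O–B–O chelate, activates only the C2 and C6 ethers for removal of methyl by chloride, the acyl group turning to the second ortho oxygen once the first is a boron aryloxide, while the C4 ether cannot reach the carbonyl and should survive at or below 0 °C.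

**Compound list**
1 | 2,4,6-trimethoxytoluene | Cc1c(OC)cc(OC)cc1OC | starting material
2 | ethyl formate | CCOC=O | starting material
3 | (2,4,6-trimethoxy-3-methylphenyl)lithium | [Li]c1c(OC)cc(OC)c(C)c1OC | intermediate
4 | 2,4,6-trimethoxy-3-methylbenzaldehyde | O=Cc1c(OC)cc(OC)c(C)c1OC | intermediate
5 | bis(2,4,6-trimethoxy-3-methylphenyl)methanol | OC(c1c(OC)cc(OC)c(C)c1OC)c1c(OC)cc(OC)c(C)c1OC | intermediate
6 | bis(2,4,6-trimethoxy-3-methylphenyl)methane | COc1cc(OC)c(C)c(OC)c1Cc1c(OC)cc(OC)c(C)c1OC | intermediate
7 | butyryl chloride | CCCC(=O)Cl | starting material
8 | 1-[2,4,6-trimethoxy-3-methyl-5-(2,4,6-trimethoxy-3-methylbenzyl)phenyl]butan-1-one (monoketone) | CCCC(=O)c1c(OC)c(C)c(OC)c(Cc2c(OC)cc(OC)c(C)c2OC)c1OC | intermediate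
9 | 1,1'-[methylenebis(2,4,6-trimethoxy-5-methyl-3,1-phenylene)]bis(butan-1-one) | CCCC(=O)c1c(OC)c(C)c(OC)c(Cc2c(OC)c(C(=O)CCC)c(OC)c(C)c2OC)c1OC | intermediate
10 | methylenebis(aspidinol), 1,1'-[methylenebis(2,6-dihydroxy-4-methoxy-5-methyl-3,1-phenylene)]bis(butan-1-one) | CCCC(=O)c1c(O)c(C)c(OC)c(Cc2c(O)c(C(=O)CCC)c(O)c(C)c2OC)c1O | target

**Step count**
Total steps: 4. Longest linear sequence: 4 steps (1 → 5 → 6 → 9 → 10).

**Steps most likely to fail**

Step 4. The ether cleavage may not stay selective. The C4 ether is twisted out of the ring plane by its two ortho substituents and may be lost together with the ortho ethers. Cleavage may also stall after one ortho ether per ring, because the first boron chelate occupies the carbonyl. Prolonged acid contact could in addition scramble the methylene bridge. The fallback sets out from 9 and returns at 10. All six ethers of 9 would be cleaved with BBr3 (CH2Cl2, −78 °C to rt, then H2O) to the hexaphenol 1,1'-[methylenebis(2,4,6-trihydroxy-5-methyl-3,1-phenylene)]bis(butan-1-one) F1. Its two C4 hydroxyls are para to a ketone, the most acidic, and unable to hydrogen-bond to it. They would be methylated with TMSCHN2 (2 equiv, toluene/MeOH, 0 °C), which should give 10 without C-methylation.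

Step 3. Ipso attack of the acylium ion or of a proton at C5 may cut the bridge and redistribute the benzyl fragments, or the reaction may stop at monoketone 8 after one acylation. The fallback sets out from 6 and returns at 9, and it avoids Lewis and protic acid altogether. Both free positions of 6 would be brominated with NBS (MeCN, 0 °C) to bis(3-bromo-2,4,6-trimethoxy-5-methylphenyl)methane F2. Double bromine–lithium exchange (n-BuLi, THF, −78 °C) would give [methylenebis(2,4,6-trimethoxy-5-methyl-3,1-phenylene)]dilithium F3. Acylation of this with N-methoxy-N-methylbutanamide (−78 to 0 °C, then H2O) should give 9.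

Step 1. Metalation of the C-methyl group may compete with ring metalation, or the sequence may stop at the aldehyde because the second addition is hindered. The fallback sets out from 1 and returns at 5. One portion of 1 would be formylated under Vilsmeier–Haack conditions (POCl3, DMF, 0 °C to rt, then H2O) to give aldehyde 4 as an isolated compound. A second portion would be brominated with NBS (MeCN, 0 °C) to 1-bromo-2,4,6-trimethoxy-3-methylbenzene F4. Bromine–lithium exchange (n-BuLi, THF, −78 °C) would give aryllithium 3 at a defined site, and its addition to 4 followed by water should give 5.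

**Further compounds**
F1 | step 4 | 1,1'-[methylenebis(2,4,6-trihydroxy-5-methyl-3,1-phenylene)]bis(butan-1-one) | CCCC(=O)c1c(O)c(C)c(O)c(Cc2c(O)c(C(=O)CCC)c(O)c(C)c2O)c1O
F2 | step 3 | bis(3-bromo-2,4,6-trimethoxy-5-methylphenyl)methane | COc1c(Br)c(OC)c(C)c(OC)c1Cc1c(OC)c(Br)c(OC)c(C)c1OC
F3 | step 3 | [methylenebis(2,4,6-trimethoxy-5-methyl-3,1-phenylene)]dilithium | COc1c([Li])c(OC)c(C)c(OC)c1Cc1c(OC)c([Li])c(OC)c(C)c1OC
F4 | step 1 | 1-bromo-2,4,6-trimethoxy-3-methylbenzene | COc1cc(OC)c(C)c(OC)c1Br
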